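**Plan**

1. Cembrane numbering is used: C1 carries the isopropyl group, C4 the methyl ester (C18), C7 the acetate, C8 the methyl group and the lactone oxygen, C12 the lactone carbonyl (C20). The acetate is removed first, then the lactone O–C8 bond is cut to a monocyclic (7R,8R)-7,8-epoxide whose C20 carboxyl is a tert-butyl ester.
2. Enabling feature: the C20 carboxyl on C12 lies 1,5 to the quaternary C8 across the (11Z)-enoate, and the oxygens on C7 and C8 are anti. That is the imprint of a trans-oxirane opened at its tertiary carbon, so one 7-exo opening bridges the fourteen-membered ring with the seven-membered lactone and sets C8.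
3. The carbocycle is cut at C3=C4 (intramolecular HWE), then at C11=C12 (Z-selective Ando olefination) and at C4–C5 and C12–C13 (phosphonoacetate alkylations), leaving a C5–C11 epoxy aldehyde and a C13–C3 alkenyl iodide.
4. Forward: the C5–C11 piece comes from Johnson–Claisen rearrangement and Shi epoxidation, the C13–C3 piece from hydroalumination–iodination and oxirane opening. After union, the fourteen-membered ring is closed first, the lactone second, and acetylation ends the route.
5. Stereochemistry: C7 and C8 come from Shi epoxidation of an (E)-alkene as (7R,8R), and C8 is inverted to S in the lactonisation. Alkene geometries come from the Claisen chair (7E), trans-hydroalumination (1E), Ando olefination (11Z) and HWE (3E).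

Key step: step 17

Remark: compounds 1, 2, 4, 7, 9, 12, 13, 15, 16, 19, 21, 27 and 34 are taken as purchasable, and the racemic centres in 3, 25 and 28 are left uncontrolled because later steps destroy them.

**Route**

Step 1
Reactants: 1 3-[(tert-butyldimethylsilyl)oxy]propanal; 2 prop-1-en-2-ylmagnesium bromide
Product: 3 rac-5-[(tert-butyldimethylsilyl)oxy]-2-methylpent-1-en-3-ol
Conditions: 2 (1.2 equiv), THF, –78 → 0 °C; aqueous work-up
Reagents that add atoms: prop-1-en-2-ylmagnesium bromide 2, C=C(C)[Mg]Br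
Why: Grignard 1,2-addition to the aldehyde gives the isopropenyl carbinol, whose stereocenter needs no control because the next step converts it into an alkene carbon.

Step 2
Reactants: 3 rac-5-[(tert-butyldimethylsilyl)oxy]-2-methylpent-1-en-3-ol; 4 1,1,1-triethoxyethane
Product: 6 ethyl (4E)-7-[(tert-butyldimethylsilyl)oxy]-4-methylhept-4-enoate, via mixed ketene acetal 5 (not isolated)
Conditions: 4 (5 equiv), EtCO2H (cat.), 140 °C, EtOH distilled off
Reagents that add atoms: 1,1,1-triethoxyethane 4, CC(OCC)(OCC)OCC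
Why: The Johnson–Claisen rearrangement passes through a chair transition state with the CH2CH2OTBS group equatorial and should therefore give the (E)-trisubstituted C7=C8 alkene together with the C9–C11 ester arm.

Step 3
Reactants: 6 ethyl (4E)-7-[(tert-butyldimethylsilyl)oxy]-4-methylhept-4-enoate; 7 dibromotriphenylphosphorane
Product: 8 ethyl (4E)-7-bromo-4-methylhept-4-enoate
Conditions: Ph3PBr2 (1.5 equiv), CH2Cl2, 0 °C → rt
Reagents that add atoms: dibromotriphenylphosphorane 7, BrP(Br)(c1ccccc1)(c1ccccc1)c1ccccc1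
Why: Direct conversion of a primary silyl ether into a bromide with Ph3PBr2 (oxyphosphonium formation, then SN2 by bromide) is neutral and installs the C5 leaving group before the acid-sensitive oxirane exists.

Step 4
Reactants: 8 ethyl (4E)-7-bromo-4-methylhept-4-enoate; 9 potassium peroxymonosulfate
Product: 10 ethyl 3-[(2R,3R)-3-(2-bromoethyl)-2-methyloxiran-2-yl]propanoate
Conditions: 1,2:4,5-di-O-isopropylidene-β-D-erythro-2,3-hexodiulo-2,6-pyranose (0.3 equiv), KHSO5 (as Oxone), K2CO3, Bu4NHSO4, MeCN/CH2(OMe)2/aq Na2B4O7–Na2EDTA, pH about 10.5, 0 °C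
Reagents that add atoms: potassium peroxymonosulfate 9, [K+].[O-]S(=O)(=O)OO
Why: In the Shi epoxidation the dioxirane of the D-fructose-derived ketone delivers oxygen through a spiro transition state to one face of the only alkene present, an unfunctionalised (E)-trisubstituted olefin, and should set C7 and C8 as R,R.

Step 5
Reactants: 10 ethyl 3-[(2R,3R)-3-(2-bromoethyl)-2-methyloxiran-2-yl]propanoate
Product: 11 3-[(2R,3R)-3-(2-bromoethyl)-2-methyloxiran-2-yl]propanal
Conditions: iBu2AlH (1.1 equiv), CH2Cl2, –78 °C; aq KNaC4H4O6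
Reagents that add atoms: none
Why: Partial ester reduction with iBu2AlH at –78 °C stops at the aluminium hemiacetal, which releases the C11 aldehyde on work-up while the bromide and the oxirane are untouched.

Step 6
Reactants: 12 diphenyl phosphite; 13 tert-butyl bromoacetate
Product: 14 tert-butyl 2-(diphenoxyphosphoryl)acetate
Conditions: Et3N, CH2Cl2, 0 °C → rt
Reagents that add atoms: tert-butyl bromoacetate 13, CC(C)(C)OC(=O)CBr
Why: Michaelis–Becker-type P-alkylation of the phosphite anion by the α-bromo ester gives the diaryl phosphonoacetate (Ando reagent) whose tert-butyl ester is the latent lactone carboxyl.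

Step 7
Reactants: 15 4-methylpent-2-yn-1-ol; 16 iodine
Product: 18 (2Z)-3-iodo-4-methylpent-2-en-1-ol, via cyclic sodium alkenylalanate 17 (not isolated)
Conditions: NaAlH2(OCH2CH2OMe)2 (1.6 equiv), THF, 0 °C → rt; then I2, –78 → 0 °C
Reagents that add atoms: iodine 16, II
Why: Hydroxyl-directed trans-hydroalumination puts aluminium on the isopropyl-bearing carbon (C1) and hydride on C2, and iodinolysis with retention gives the iodoalkene with iodine cis to the CH2OH group, which fixes the C1=C2 geometry.

Step 8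
Reactants: 18 (2Z)-3-iodo-4-methylpent-2-en-1-ol; 19 1-(chloromethyl)-4-methoxybenzene
Product: 20 1-({[(2Z)-3-iodo-4-methylpent-2-en-1-yl]oxy}methyl)-4-methoxybenzene
Conditions: NaH, PMBCl, Bu4NI (cat.), THF/DMF, 0 °C → rt
Reagents that add atoms: 1-(chloromethyl)-4-methoxybenzene 19, COc1ccc(CCl)cc1
Why: Williamson etherification masks the future C3 aldehyde as a PMB ether that tolerates organolithium and olefination bases and is later removed oxidatively without acid.

Step 9
Reactants: 20 1-({[(2Z)-3-iodo-4-methylpent-2-en-1-yl]oxy}methyl)-4-methoxybenzene; 21 oxirane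
Product: 23 (3E)-5-[(4-methoxyphenyl)methoxy]-3-(propan-2-yl)pent-3-en-1-ol, via alkenyllithium 22 (not isolated)
Conditions: t-BuLi (2.1 equiv), Et2O, –78 °C; then oxirane, BF3·OEt2, –78 °C
Reagents that add atoms: oxirane 21, C1CO1
Why: Iodine–lithium exchange proceeds with retention of alkene geometry, and opening of the BF3-activated oxirane by the alkenyllithium adds C14–C13 cis to the CH2OPMB group.

Step 10
Reactants: 23 (3E)-5-[(4-methoxyphenyl)methoxy]-3-(propan-2-yl)pent-3-en-1-ol; 16 iodine
Product: 24 1-({[(2E)-5-iodo-3-(propan-2-yl)pent-2-en-1-yl]oxy}methyl)-4-methoxybenzene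
Conditions: I2, PPh3, imidazole, CH2Cl2, 0 °C
Reagents that add atoms: iodine 16, II
Why: Appel-type iodination converts the primary alcohol into the iodide by SN2 displacement of the oxyphosphonium ion under buffered conditions that leave the allylic PMB ether alone.

Step 11
Reactants: 24 1-({[(2E)-5-iodo-3-(propan-2-yl)pent-2-en-1-yl]oxy}methyl)-4-methoxybenzene; 14 tert-butyl 2-(diphenoxyphosphoryl)acetate
Product: 25 tert-butyl (5E)-2-(diphenoxyphosphoryl)-7-[(4-methoxyphenyl)methoxy]-5-(propan-2-yl)hept-5-enoate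
Conditions: 14 (2 equiv), NaH, DMSO, rt; then 24, rt → 40 °C
Reagents that add atoms: tert-butyl 2-(diphenoxyphosphoryl)acetate 14, CC(C)(C)OC(=O)CP(=O)(Oc1ccccc1)Oc1ccccc1
Why: C-alkylation of the stabilised phosphonoacetate anion by the primary iodide forms the C12–C13 bond, and the new stereocenter is irrelevant because C12 becomes sp2 in the next step.

Step 12
Reactants: 25 tert-butyl (5E)-2-(diphenoxyphosphoryl)-7-[(4-methoxyphenyl)methoxy]-5-(propan-2-yl)hept-5-enoate; 11 3-[(2R,3R)-3-(2-bromoethyl)-2-methyloxiran-2-yl]propanal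
Product: 26 tert-butyl (2Z,5E)-2-{3-[(2R,3R)-3-(2-bromoethyl)-2-methyloxiran-2-yl]propylidene}-7-[(4-methoxyphenyl)methoxy]-5-(propan-2-yl)hept-5-enoate
Conditions: NaH, THF, 0 °C; then 11, –78 → 0 °C
Reagents that add atoms: aldehyde 11, O=CCC[C@@]1(C)O[C@@H]1CCBr
Why: In the Ando variant of the Horner–Wadsworth–Emmons reaction the electron-poor diaryl phosphonate collapses through the oxaphosphetane faster than the adducts equilibrate, so the kinetic (Z)-enoate with the tert-butoxycarbonyl group cis to C10 should predominate while the primary bromide stays inert at low temperature.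

Step 13
Reactants: 26 tert-butyl (2Z,5E)-2-{3-[(2R,3R)-3-(2-bromoethyl)-2-methyloxiran-2-yl]propylidene}-7-[(4-methoxyphenyl)methoxy]-5-(propan-2-yl)hept-5-enoate; 27 methyl 2-(dimethoxyphosphoryl)acetate
Product: 28 tert-butyl (2Z,5E)-2-{3-[(2R,3R)-3-[3-(dimethoxyphosphoryl)-4-methoxy-4-oxobutyl]-2-methyloxiran-2-yl]propylidene}-7-[(4-methoxyphenyl)methoxy]-5-(propan-2-yl)hept-5-enoate
Conditions: 27 (3 equiv), NaH, NaI (cat.), DMF, 50 °C
Reagents that add atoms: methyl 2-(dimethoxyphosphoryl)acetate 27, COC(=O)CP(=O)(OC)OC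
Why: SN2 alkylation of sodium trimethyl phosphonoacetate by the primary bromide under iodide catalysis attaches C4 with its methyl ester and phosphonate, and the weakly basic carbanion should spare the trisubstituted oxirane and the hindered enoate.

Step 14
Reactants: 28 tert-butyl (2Z,5E)-2-{3-[(2R,3R)-3-[3-(dimethoxyphosphoryl)-4-methoxy-4-oxobutyl]-2-methyloxiran-2-yl]propylidene}-7-[(4-methoxyphenyl)methoxy]-5-(propan-2-yl)hept-5-enoate
Product: 29 tert-butyl (2Z,5E)-2-{3-[(2R,3R)-3-[3-(dimethoxyphosphoryl)-4-methoxy-4-oxobutyl]-2-methyloxiran-2-yl]propylidene}-7-hydroxy-5-(propan-2-yl)hept-5-enoate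
Conditions: DDQ, CH2Cl2/pH 7 phosphate buffer, 0 °C
Reagents that add atoms: none
Why: Oxidative PMB cleavage with DDQ proceeds through a benzylic oxocarbenium ion that water hydrolyses, which frees the allylic alcohol under buffered conditions the oxirane tolerates.

Step 15
Reactants: 29 tert-butyl (2Z,5E)-2-{3-[(2R,3R)-3-[3-(dimethoxyphosphoryl)-4-methoxy-4-oxobutyl]-2-methyloxiran-2-yl]propylidene}-7-hydroxy-5-(propan-2-yl)hept-5-enoate
Product: 30 tert-butyl (2Z,5E)-2-{3-[(2R,3R)-3-[3-(dimethoxyphosphoryl)-4-methoxy-4-oxobutyl]-2-methyloxiran-2-yl]propylidene}-7-oxo-5-(propan-2-yl)hept-5-enoate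
Conditions: MnO2 (excess), CH2Cl2, rt
Reagents that add atoms: none
Why: Allylic oxidation on the MnO2 surface is neutral and selective for the allylic alcohol, so the C1=C2 geometry, the oxirane and the acidic phosphonoacetate should survive.

Step 16
Reactants: 30 tert-butyl (2Z,5E)-2-{3-[(2R,3R)-3-[3-(dimethoxyphosphoryl)-4-methoxy-4-oxobutyl]-2-methyloxiran-2-yl]propylidene}-7-oxo-5-(propan-2-yl)hept-5-enoate
Product: 31 20-tert-butyl 18-methyl (1E,3E,7R,8R,11Z)-7,8-epoxycembra-1,3,11-triene-18,20-dioate
Conditions: LiCl, DBU, MeCN, 1 mM (slow addition), rt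
Reagents that add atoms: none
Why: The intramolecular Horner–Wadsworth–Emmons reaction under Masamune–Roush conditions at high dilution closes the fourteen-membered carbocycle at C3=C4, and the thermodynamically preferred geometry with the ester trans to C2 is the one required.

Step 17
Reactants: 31 20-tert-butyl 18-methyl (1E,3E,7R,8R,11Z)-7,8-epoxycembra-1,3,11-triene-18,20-dioate
Product: 33 methyl (1E,3E,7R,8S,11Z)-7-hydroxy-20-oxo-8,20-epoxycembra-1,3,11-trien-18-oate, via bridged dioxocarbenium zwitterion 32 (not isolated)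
Conditions: BF3·OEt2 (0.3 equiv), CH2Cl2, –78 → –30 °C; aq NaHCO3
Reagents that add atoms: none
Why: BF3 binds the oxirane oxygen and weakens the C8–O bond at the tertiary carbon, and the carbonyl oxygen of the C20 tert-butyl ester, held 1,5 to C8 by the (11Z)-enoate, attacks C8 anti to the oxirane oxygen to give zwitterion 32, which loses 2-methylpropene and a proton to leave the lactone and return the Lewis acid. The closest known reaction type is the Lewis-acid-promoted opening of epoxides by a neighbouring tert-butyl ester or carbonate to give hydroxy lactones or cyclic carbonates. The seven-membered ε-lactone closes in the 7-exo-tet mode at the oxirane, across the fourteen-membered ring. C8 is set by inversion of the (8R)-oxirane carbon and becomes S, while C7 keeps the R configuration from the Shi epoxidation because its C–O bond is not broken. The step needs attack at C8 and not C7, and participation of the C20 ester and not the C18 ester: the tertiary carbon carries most of the positive charge and the exo mode gives the seven- and not the eight-membered ring, and only the tert-butyl ester can dealkylate irreversibly, so a six-membered adduct of the methyl ester at C7 should revert.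

Step 18
Reactants: 33 methyl (1E,3E,7R,8S,11Z)-7-hydroxy-20-oxo-8,20-epoxycembra-1,3,11-trien-18-oate; 34 acetic anhydride
Product: 35 Sarcrassin D
Conditions: Ac2O, DMAP, pyridine, CH2Cl2, rt
Reagents that add atoms: acetic anhydride 34, CC(=O)OC(C)=O
Why: DMAP-catalysed acylation of the hindered secondary C7 alcohol proceeds with retention at C7 and completes the target.

**Compound list**

1 | 3-[(tert-butyldimethylsilyl)oxy]propanal | O=CCCO[Si](C)(C)C(C)(C)C | starting material
2 | prop-1-en-2-ylmagnesium bromide (isopropenylmagnesium bromide) | C=C(C)[Mg]Br | starting material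
3 | rac-5-[(tert-butyldimethylsilyl)oxy]-2-methylpent-1-en-3-ol | C=C(C)C(O)CCO[Si](C)(C)C(C)(C)C | intermediate
4 | 1,1,1-triethoxyethane (triethyl orthoacetate) | CC(OCC)(OCC)OCC | starting material
5 | mixed ketene acetal tert-butyl({3-[(1-ethoxyethenyl)oxy]-4-methylpent-4-en-1-yl}oxy)dimethylsilane (formed in the flask) | C=C(OCC)OC(CCO[Si](C)(C)C(C)(C)C)C(C)=C | intermediate
6 | ethyl (4E)-7-[(tert-butyldimethylsilyl)oxy]-4-methylhept-4-enoate | CCOC(=O)CC/C(C)=C/CCO[Si](C)(C)C(C)(C)C | intermediate
7 | dibromotriphenylphosphorane | BrP(Br)(c1ccccc1)(c1ccccc1)c1ccccc1 | starting material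
8 | ethyl (4E)-7-bromo-4-methylhept-4-enoate | CCOC(=O)CC/C(C)=C/CCBr | intermediate
9 | potassium peroxymonosulfate (active component of Oxone) | [K+].[O-]S(=O)(=O)OO | starting material
10 | ethyl 3-[(2R,3R)-3-(2-bromoethyl)-2-methyloxiran-2-yl]propanoate | CCOC(=O)CC[C@@]1(C)O[C@@H]1CCBr | intermediate
11 | 3-[(2R,3R)-3-(2-bromoethyl)-2-methyloxiran-2-yl]propanal | O=CCC[C@@]1(C)O[C@@H]1CCBr | intermediate
12 | diphenyl phosphite | O=[PH](Oc1ccccc1)Oc1ccccc1 | starting material
13 | tert-butyl bromoacetate | CC(C)(C)OC(=O)CBr | starting material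
14 | tert-butyl 2-(diphenoxyphosphoryl)acetate | CC(C)(C)OC(=O)CP(=O)(Oc1ccccc1)Oc1ccccc1 | intermediate
15 | 4-methylpent-2-yn-1-ol | CC(C)C#CCO | starting material
16 | iodine | II | starting material
17 | cyclic sodium alkenylalanate: five-membered O–CH2–CH=C(iPr)–Al ring with two 2-methoxyethoxy groups on aluminium (formed in the flask) | [Na+].COCCO[Al-]1(OCCOC)OCC=C1C(C)C | intermediate
18 | (2Z)-3-iodo-4-methylpent-2-en-1-ol | CC(C)/C(I)=C/CO | intermediate
19 | 1-(chloromethyl)-4-methoxybenzene (PMBCl) | COc1ccc(CCl)cc1 | starting material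
20 | 1-({[(2Z)-3-iodo-4-methylpent-2-en-1-yl]oxy}methyl)-4-methoxybenzene | CC(C)/C(I)=C/COCc1ccc(OC)cc1 | intermediate
21 | oxirane | C1CO1 | starting material
22 | alkenyllithium {(1E)-3-[(4-methoxyphenyl)methoxy]-1-(propan-2-yl)prop-1-en-1-yl}lithium, lithium cis to CH2OPMB (formed in the flask) | CC(C)/C([Li])=C/COCc1ccc(OC)cc1 | intermediate
23 | (3E)-5-[(4-methoxyphenyl)methoxy]-3-(propan-2-yl)pent-3-en-1-ol | CC(C)/C(CCO)=C/COCc1ccc(OC)cc1 | intermediate
24 | 1-({[(2E)-5-iodo-3-(propan-2-yl)pent-2-en-1-yl]oxy}methyl)-4-methoxybenzene | CC(C)/C(CCI)=C/COCc1ccc(OC)cc1 | intermediate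
25 | tert-butyl (5E)-2-(diphenoxyphosphoryl)-7-[(4-methoxyphenyl)methoxy]-5-(propan-2-yl)hept-5-enoate (racemic) | CC(C)/C(CCC(C(=O)OC(C)(C)C)P(=O)(Oc1ccccc1)Oc1ccccc1)=C/COCc1ccc(OC)cc1 | intermediate
26 | tert-butyl (2Z,5E)-2-{3-[(2R,3R)-3-(2-bromoethyl)-2-methyloxiran-2-yl]propylidene}-7-[(4-methoxyphenyl)methoxy]-5-(propan-2-yl)hept-5-enoate | CC(C)(C)OC(=O)/C(CC/C(=C\COCc1ccc(OC)cc1)C(C)C)=C\CC[C@@]1(C)O[C@@H]1CCBr | intermediate
27 | methyl 2-(dimethoxyphosphoryl)acetate (trimethyl phosphonoacetate) | COC(=O)CP(=O)(OC)OC | starting material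
28 | tert-butyl (2Z,5E)-2-{3-[(2R,3R)-3-[3-(dimethoxyphosphoryl)-4-methoxy-4-oxobutyl]-2-methyloxiran-2-yl]propylidene}-7-[(4-methoxyphenyl)methoxy]-5-(propan-2-yl)hept-5-enoate (both epimers at the phosphonate carbon) | CC(C)(C)OC(=O)/C(CC/C(=C\COCc1ccc(OC)cc1)C(C)C)=C\CC[C@@]1(C)O[C@@H]1CCC(C(=O)OC)P(=O)(OC)OC | intermediate
29 | 7-hydroxy analogue of 28 (allylic alcohol at C3) | CC(C)(C)OC(=O)/C(CC/C(=C\CO)C(C)C)=C\CC[C@@]1(C)O[C@@H]1CCC(C(=O)OC)P(=O)(OC)OC | intermediate
30 | 7-oxo analogue of 28 (enal at C3) | CC(C)(C)OC(=O)/C(CC/C(=C\C=O)C(C)C)=C\CC[C@@]1(C)O[C@@H]1CCC(C(=O)OC)P(=O)(OC)OC | intermediate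
31 | 20-tert-butyl 18-methyl (1E,3E,7R,8R,11Z)-7,8-epoxycembra-1,3,11-triene-18,20-dioate (fourteen-membered carbocycle) | COC(=O)/C1=C/C=C(/C(C)C)CC/C(C(=O)OC(C)(C)C)=C/CC[C@@]2(C)O[C@@H]2CC1 | intermediate
32 | bridged tert-butoxy dioxocarbenium ion with C7 alkoxytrifluoroborate (zwitterion, formed in the flask) | COC(=O)/C1=C/C=C(/C(C)C)CCC2=CCC[C@](C)(O[C+]2OC(C)(C)C)[C@H](O[B-](F)(F)F)CC1 | intermediate
33 | methyl (1E,3E,7R,8S,11Z)-7-hydroxy-20-oxo-8,20-epoxycembra-1,3,11-trien-18-oate (7-O-deacetylsarcrassin D) | COC(=O)/C1=C/C=C(/C(C)C)CCC2=CCC[C@](C)(OC2=O)[C@H](O)CC1 | intermediate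
34 | acetic anhydride | CC(=O)OC(C)=O | starting material
35 | Sarcrassin D | COC(=O)/C1=C/C=C(/C(C)C)CCC2=CCC[C@](C)(OC2=O)[C@H](OC(C)=O)CC1 | target

**Step count and risks**

Total step count: 18. Longest linear sequence: 12 steps (steps 1–5, then 12–18; the branch through steps 7–11, then 12–18, is equally long).

Steps most likely to fail:

Step 17. The intended ester participation may lose to transannular pathways of the activated oxirane: hydride shift to a C7 ketone, proton loss to allylic alcohols, or attack by the diene. The fallback runs the same oxirane-opening lactonisation before the carbocycle exists, where no ring holds a π-nucleophile near C8, and closes the fourteen-membered ring last. It sets out from 28. BF3·OEt2 (1.2 equiv) in CH2Cl2 at –78 °C should give the acyclic hydroxy lactone F1. Ac2O, DMAP and pyridine give the acetate F2. DDQ in buffered CH2Cl2 gives the allylic alcohol F3, and MnO2 gives the enal F4. LiCl and DBU in MeCN at high dilution then close the carbocycle by HWE olefination, and the route comes back at 35.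

Step 16. Ring closure may lose to oligomerisation, the enal may lose its C1=C2 geometry by reversible γ-deprotonation under base, and the E selectivity at C3=C4 may be incomplete. The fallback closes the ring at the C3–C4 single bond by palladium-catalysed allylic alkylation and introduces the unsaturation afterwards. It sets out from 26. Alkylation of methyl (phenylsulfonyl)acetate (NaH, NaI, DMF, 50 °C) gives the sulfonyl ester F5. DDQ gives the allylic alcohol F6, and ClCO2Me with pyridine gives the allylic methyl carbonate F7. Pd(PPh3)4 (a zerovalent palladium complex) in THF at high dilution should give the macrocyclic sulfone F8 by attack of the sulfonyl ester carbanion at the primary allyl terminus C3. The C1=C2 geometry holds only if this attack is faster than isomerisation of the allyl complex. DBU then eliminates benzenesulfinate towards the allylic C3 hydrogen, and the route comes back at 31.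

Step 9. The iodine–lithium exchange may be incomplete, the hindered alkenyllithium may be protonated before it meets the oxirane, or the Lewis acid may cleave the allylic PMB ether. The fallback builds the same trisubstituted alkene by syn-carbocupration of an ynoate. It sets out from purchasable tert-butyl(but-3-yn-1-yloxy)dimethylsilane. n-BuLi and then ClCO2Me in THF at –78 °C give the ynoate F9. i-PrMgCl with CuI in THF at –78 °C adds the isopropyl group syn to copper and gives the (E)-enoate F10, with isopropyl trans to the ester. iBu2AlH gives the allylic alcohol F11, NaH and PMBCl give the PMB ether F12, and Bu4NF removes the silyl group, so the route comes back at 23.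

Further compounds
F1 | step 17 | acyclic (7R,8S)-7-hydroxy-8,20-lactone carrying the C4 phosphonoacetate arm and the C3 PMB ether | O=C1O[C@](C)([C@H](O)CCC(C(=O)OC)P(=O)(OC)OC)CCC=C1CC/C(=C\COCc2ccc(OC)cc2)C(C)C
F2 | step 17 | 7-O-acetate of F1 | O=C1O[C@](C)([C@H](OC(C)=O)CCC(C(=O)OC)P(=O)(OC)OC)CCC=C1CC/C(=C\COCc2ccc(OC)cc2)C(C)C
F3 | step 17 | allylic alcohol from F2 (free C3 hydroxyl) | O=C1O[C@](C)([C@H](OC(C)=O)CCC(C(=O)OC)P(=O)(OC)OC)CCC=C1CC/C(=C\CO)C(C)C
F4 | step 17 | enal from F3 (C3 aldehyde) | O=C1O[C@](C)([C@H](OC(C)=O)CCC(C(=O)OC)P(=O)(OC)OC)CCC=C1CC/C(=C\C=O)C(C)C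
F5 | step 16 | sulfonyl ester: 26 with bromide replaced by CH(CO2Me)SO2Ph | CC(C)(C)OC(=O)/C(CC/C(=C\COCc1ccc(OC)cc1)C(C)C)=C\CC[C@@]1(C)O[C@@H]1CCC(C(=O)OC)S(=O)(=O)c1ccccc1
F6 | step 16 | allylic alcohol from F5 | CC(C)(C)OC(=O)/C(CC/C(=C\CO)C(C)C)=C\CC[C@@]1(C)O[C@@H]1CCC(C(=O)OC)S(=O)(=O)c1ccccc1
F7 | step 16 | allylic methyl carbonate from F6 | CC(C)(C)OC(=O)/C(CC/C(=C\COC(=O)OC)C(C)C)=C\CC[C@@]1(C)O[C@@H]1CCC(C(=O)OC)S(=O)(=O)c1ccccc1
F8 | step 16 | macrocyclic sulfone: fourteen-membered ring with C4 bearing CO2Me and SO2Ph, C3 saturated | COC(=O)C1(S(=O)(=O)c2ccccc2)C/C=C(/C(C)C)CC/C(C(=O)OC(C)(C)C)=C/CC[C@@]2(C)O[C@@H]2CC1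
F9 | step 9 | methyl 5-[(tert-butyldimethylsilyl)oxy]pent-2-ynoate | COC(=O)C#CCCO[Si](C)(C)C(C)(C)C
F10 | step 9 | methyl (2E)-5-[(tert-butyldimethylsilyl)oxy]-3-(propan-2-yl)pent-2-enoate | COC(=O)/C=C(\CCO[Si](C)(C)C(C)(C)C)C(C)C
F11 | step 9 | (2E)-5-[(tert-butyldimethylsilyl)oxy]-3-(propan-2-yl)pent-2-en-1-ol | OC/C=C(\CCO[Si](C)(C)C(C)(C)C)C(C)C
F12 | step 9 | tert-butyl({(3E)-5-[(4-methoxyphenyl)methoxy]-3-(propan-2-yl)pent-3-en-1-yl}oxy)dimethylsilane | COc1ccc(COC/C=C(\CCO[Si](C)(C)C(C)(C)C)C(C)C)cc1
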